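## Retrosynthetic overview

1. Numbering (carotenoid convention): ring A is the 3,4-didehydro ring (C1–C6, alkyne C7≡C8); ring B is the hydroxylated ring (C1'–C6', alkyne C7'≡C8'); the chain runs C9–C15 and C15'–C9'.
2. C40 is cut into C15 + C10 + C15 by two Wittig disconnections at C11=C12 and C11'=C12', giving an all-E triene dialdehyde and two enynyl tributylphosphonium salts.
3. Ring B half: Sonogashira disconnection at C6'–C7' gives a cyclohexenyl triflate from a purchased (R)-hydroxy ketone (ring B preformed, source of C3') and an (E)-enynol that also serves the ring A half.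
4. Ring A half: [3+3] disconnection of C1–C2 and C4–C5 into an allyl phosphorus ylide (C2–C3–C4) and an acyclic α-alkynyl enone already carrying the side chain; the forward reaction is a Michael addition/intramolecular Wittig annulation followed in the same flask by a proton shift into conjugation. Enabling feature: ring A holds an unsubstituted allyl segment C2H2–C3H=C4H between the gem-dimethyl carbon C1 and the methyl-bearing C5, which are 1,3-related through the alkynyl carbon C6, so C5/C6/C1 map onto the carbonyl/α/β carbons of mesityl oxide.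
5. Ring order: ring B is carried in from the start; ring A is the only ring made (step 3).

Key step: step 3

Assumption: the enantiopure hydroxy ketone used in step 5 (industrial zeaxanthin building block) is taken as purchasable; its carbinol centre is carried unchanged into C3' of the target.

## Route

Step 1
Reactants: 1 mesityl oxide (4-methylpent-3-en-2-one)
Product: 3 3-bromo-4-methylpent-3-en-2-one, via mesityl oxide dibromide 2 (not isolated)
Conditions: Br2, CH2Cl2, 0 °C; then Et3N, 0 °C to rt
Reagents that add atoms: bromine, BrBr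
Why: Anti addition of Br2 to the enone C=C and E1cB loss of HBr (acidic α-proton, tertiary β-bromide) should return the conjugated α-bromo enone, the usual bromination–dehydrobromination route to 2-bromo enones.

Step 2
Reactants: 3 3-bromo-4-methylpent-3-en-2-one; 4 (2E)-3-methylpent-2-en-4-yn-1-ol
Product: 5 (6E)-8-hydroxy-6-methyl-3-(propan-2-ylidene)oct-6-en-4-yn-2-one
Conditions: PdCl2(PPh3)2 (3 mol %), CuI (6 mol %), Et3N, THF, degassed, rt to 45 °C
Reagents that add atoms: none
Why: Sonogashira coupling: the C(sp2)–Br bond of an α-bromo enone is activated for oxidative addition to zerovalent palladium, the copper acetylide of 4 transmetalates, and the E geometry and free hydroxyl of 4 are not touched.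

Step 3
Reactants: 5 (6E)-8-hydroxy-6-methyl-3-(propan-2-ylidene)oct-6-en-4-yn-2-one; 6 allyltriphenylphosphonium bromide
Product: 9 (2E)-3-methyl-5-(2,6,6-trimethylcyclohexa-1,3-dien-1-yl)pent-2-en-4-yn-1-ol, via allylidenetriphenylphosphorane 7 (not isolated), via cyclohexa-2,4-diene isomer 8 (not isolated)
Conditions: 6 (1.5 equiv), KOt-Bu (1.5 equiv), THF, 0 °C; add 5, 0 to 50 °C; then KOt-Bu (2.5 equiv), DMSO, rt; aq. NH4Cl
Reagents that add atoms: none
Why: The γ-carbon of ylide 7 adds in a Michael reaction to the β,β-dimethyl carbon C1 of enone 5 (C1–C2 bond, quaternary centre), proton transfer from C2 turns the vinylphosphonium enolate into a new allylic ylide, and intramolecular Wittig olefination of the C5 methyl ketone (C4–C5 bond, loss of Ph3PO) closes ring A as cyclohexa-2,4-diene 8. The closest known reaction type is the [3+3] cyclohexadiene annulation of allylidenetriphenylphosphorane with enones and alkylidene β-keto esters (Michael addition/intramolecular Wittig). Ring A closes by a six-membered intramolecular Wittig reaction (6-exo-trig attack of ylide carbon C4 on the C5 carbonyl through an oxaphosphetane), the cis C2=C3 geometry being reachable by rotation in the delocalised ylide. KOt-Bu in DMSO should then remove the doubly allylic, propargylic C6–H of 8 and reprotonate at C2 (base-mediated 1,5-prototropic shift), giving the fully conjugated dienyne 9 as the thermodynamic sink; no stereocentre remains, since C6 of racemic 8 becomes sp2. The step needs conjugate γ-attack in place of direct carbonyl olefination: a semi-stabilised ylide olefinates a hindered ketone only slowly, while the linear α-alkynyl group keeps the enone planar, withdraws inductively, stabilises the enolate and adds little bulk at C1. During the base treatment the side-chain hydroxyl is present as its alkoxide, which shields C11–H from deprotonation, and the E geometry at C9=C10 keeps this alkoxide away from the alkyne.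

Step 4
Reactants: 9 (2E)-3-methyl-5-(2,6,6-trimethylcyclohexa-1,3-dien-1-yl)pent-2-en-4-yn-1-ol
Product: 11 tributyl[(2E)-3-methyl-5-(2,6,6-trimethylcyclohexa-1,3-dien-1-yl)pent-2-en-4-yn-1-yl]phosphonium bromide, via allylic bromide 10 (not isolated)
Conditions: CBr4, PPh3, CH2Cl2, −20 to 0 °C; then PBu3, 0 °C to rt, dark
Reagents that add atoms: carbon tetrabromide, BrC(Br)(Br)Br; tributylphosphine, CCCCP(CCCC)CCCC
Why: Appel bromination displaces the primary allylic hydroxyl by SN2 without allylic shift or loss of the 9E geometry, and the strongly nucleophilic trialkylphosphine then quaternises the bromide in the same flask; the tributyl salt is chosen because its ylide is expected to favour E olefination.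

Step 5
Reactants: 12 (4R,6R)-4-hydroxy-2,2,6-trimethylcyclohexan-1-one (actinol)
Product: 13 (4R,6R)-4-[(tert-butyldimethylsilyl)oxy]-2,2,6-trimethylcyclohexan-1-one
Conditions: TBSCl, imidazole, DMF, rt
Reagents that add atoms: tert-butyldimethylsilyl chloride, CC(C)(C)[Si](C)(C)Cl
Why: Imidazole-promoted silylation of the secondary alcohol; neither stereocentre is involved.

Step 6
Reactants: 13 (4R,6R)-4-[(tert-butyldimethylsilyl)oxy]-2,2,6-trimethylcyclohexan-1-one
Product: 14 (4R)-4-[(tert-butyldimethylsilyl)oxy]-2,6,6-trimethylcyclohex-1-en-1-yl trifluoromethanesulfonate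
Conditions: LDA (commercial solution), THF, −78 to 0 °C; PhNTf2, −78 °C to rt
Reagents that add atoms: N-phenylbis(trifluoromethanesulfonimide), O=S(=O)(N(c1ccccc1)S(=O)(=O)C(F)(F)F)C(F)(F)F
Why: C2 is quaternary, so the ketone can enolise only towards C6, and O-triflation of this single tetrasubstituted enolate gives the enol triflate; the C6 stereocentre is removed on purpose and C4 (the later C3') is untouched.

Step 7
Reactants: 14 (4R)-4-[(tert-butyldimethylsilyl)oxy]-2,6,6-trimethylcyclohex-1-en-1-yl trifluoromethanesulfonate; 4 (2E)-3-methylpent-2-en-4-yn-1-ol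
Product: 15 (2E)-5-[(4R)-4-[(tert-butyldimethylsilyl)oxy]-2,6,6-trimethylcyclohex-1-en-1-yl]-3-methylpent-2-en-4-yn-1-ol
Conditions: Pd(PPh3)4 (5 mol %), CuI (10 mol %), i-Pr2NH, DMF, degassed, rt to 40 °C
Reagents that add atoms: none
Why: Sonogashira coupling of the cyclohexenyl triflate with the terminal alkyne forms C6'–C7' and takes 9'E directly from the geometry of 4.

Step 8
Reactants: 15 (2E)-5-[(4R)-4-[(tert-butyldimethylsilyl)oxy]-2,6,6-trimethylcyclohex-1-en-1-yl]-3-methylpent-2-en-4-yn-1-ol
Product: 17 tributyl[(2E)-5-[(4R)-4-[(tert-butyldimethylsilyl)oxy]-2,6,6-trimethylcyclohex-1-en-1-yl]-3-methylpent-2-en-4-yn-1-yl]phosphonium bromide, via allylic bromide 16 (not isolated)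
Conditions: CBr4, PPh3, CH2Cl2, −20 to 0 °C; then PBu3, 0 °C to rt, dark
Reagents that add atoms: carbon tetrabromide, BrC(Br)(Br)Br; tributylphosphine, CCCCP(CCCC)CCCC
Why: Appel bromination (SN2, geometry retained, silyl ether stable under these neutral cold conditions) followed by quaternisation with the trialkylphosphine, as in step 4.

Step 9
Reactants: 17 the ring B tributylphosphonium bromide; 18 (2E,4E,6E)-2,7-dimethylocta-2,4,6-trienedial
Product: 19 (2E,4E,6E,8E,10E)-13-[(4R)-4-[(tert-butyldimethylsilyl)oxy]-2,6,6-trimethylcyclohex-1-en-1-yl]-2,7,11-trimethyltrideca-2,4,6,8,10-pentaen-12-ynal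
Conditions: 18 (3 equiv), NaOMe, CH2Cl2, 0 °C to rt, slow addition of 17, dark
Reagents that add atoms: none
Why: Wittig olefination forms C11'=C12'; the allylic tributylphosphonium ylide is expected to favour the E alkene and to hold 9'E, and the excess of the symmetrical, non-enolisable dialdehyde limits double olefination.

Step 10
Reactants: 11 the ring A tributylphosphonium bromide; 19 the C25 aldehyde
Product: 20 tert-butyldimethylsilyl ether of the target (all-E)
Conditions: NaOMe, CH2Cl2, 0 °C to rt, dark, argon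
Reagents that add atoms: none
Why: The second Wittig olefination forms C11=C12 and completes the C40 chain with the E preference of step 9; minor Z isomers are to be removed by chromatography and crystallisation in the dark.

Step 11
Reactants: 20 tert-butyldimethylsilyl ether of the target
Product: 21 CNP0250213.1, (all-E,3'R)-3,4-didehydro-7,8,7',8'-tetradehydro-β,β-caroten-3'-ol (numbering as used here)
Conditions: TBAF, THF, rt, dark
Reagents that add atoms: none
Why: Fluoride cleaves the Si–O bond (desilylation) without affecting the base-stable polyenyne; the R configuration is retained because the C–O bond is not broken.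

## Compound list

1 | mesityl oxide (4-methylpent-3-en-2-one) | CC(=O)C=C(C)C | starting material
2 | 3,4-dibromo-4-methylpentan-2-one (mesityl oxide dibromide, racemic) | CC(=O)C(Br)C(C)(C)Br | intermediate
3 | 3-bromo-4-methylpent-3-en-2-one | CC(=O)C(Br)=C(C)C | intermediate
4 | (2E)-3-methylpent-2-en-4-yn-1-ol | C#C/C(C)=C/CO | starting material
5 | (6E)-8-hydroxy-6-methyl-3-(propan-2-ylidene)oct-6-en-4-yn-2-one | CC(=O)C(C#C/C(C)=C/CO)=C(C)C | intermediate
6 | allyltriphenylphosphonium bromide | C=CC[P+](c1ccccc1)(c1ccccc1)c1ccccc1.[Br-] | starting material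
7 | allylidenetriphenylphosphorane | C=CC=P(c1ccccc1)(c1ccccc1)c1ccccc1 | intermediate
8 | (2E)-3-methyl-5-(2,6,6-trimethylcyclohexa-2,4-dien-1-yl)pent-2-en-4-yn-1-ol (racemic at the ring carbon) | CC1=CC=CC(C)(C)C1C#C/C(C)=C/CO | intermediate
9 | (2E)-3-methyl-5-(2,6,6-trimethylcyclohexa-1,3-dien-1-yl)pent-2-en-4-yn-1-ol | CC1=C(C#C/C(C)=C/CO)C(C)(C)CC=C1 | intermediate
10 | 1-[(3E)-5-bromo-3-methylpent-3-en-1-yn-1-yl]-2,6,6-trimethylcyclohexa-1,3-diene | CC1=C(C#C/C(C)=C/CBr)C(C)(C)CC=C1 | intermediate
11 | tributyl[(2E)-3-methyl-5-(2,6,6-trimethylcyclohexa-1,3-dien-1-yl)pent-2-en-4-yn-1-yl]phosphonium bromide | CC1=C(C#C/C(C)=C/C[P+](CCCC)(CCCC)CCCC)C(C)(C)CC=C1.[Br-] | intermediate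
12 | (4R,6R)-4-hydroxy-2,2,6-trimethylcyclohexan-1-one (actinol) | O=C1C(C)(C)C[C@H](O)C[C@H]1C | starting material
13 | (4R,6R)-4-[(tert-butyldimethylsilyl)oxy]-2,2,6-trimethylcyclohexan-1-one | O=C1C(C)(C)C[C@H](O[Si](C)(C)C(C)(C)C)C[C@H]1C | intermediate
14 | (4R)-4-[(tert-butyldimethylsilyl)oxy]-2,6,6-trimethylcyclohex-1-en-1-yl trifluoromethanesulfonate | FC(F)(F)S(=O)(=O)OC1=C(C)C[C@@H](O[Si](C)(C)C(C)(C)C)CC1(C)C | intermediate
15 | (2E)-5-[(4R)-4-[(tert-butyldimethylsilyl)oxy]-2,6,6-trimethylcyclohex-1-en-1-yl]-3-methylpent-2-en-4-yn-1-ol | OC/C=C(\C)C#CC1=C(C)C[C@@H](O[Si](C)(C)C(C)(C)C)CC1(C)C | intermediate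
16 | {[(1R)-4-[(3E)-5-bromo-3-methylpent-3-en-1-yn-1-yl]-3,5,5-trimethylcyclohex-3-en-1-yl]oxy}(tert-butyl)dimethylsilane | BrC/C=C(\C)C#CC1=C(C)C[C@@H](O[Si](C)(C)C(C)(C)C)CC1(C)C | intermediate
17 | tributyl[(2E)-5-[(4R)-4-[(tert-butyldimethylsilyl)oxy]-2,6,6-trimethylcyclohex-1-en-1-yl]-3-methylpent-2-en-4-yn-1-yl]phosphonium bromide | CCCC[P+](CCCC)(CCCC)C/C=C(\C)C#CC1=C(C)C[C@@H](O[Si](C)(C)C(C)(C)C)CC1(C)C.[Br-] | intermediate
18 | (2E,4E,6E)-2,7-dimethylocta-2,4,6-trienedial | O=C/C(C)=C/C=C/C=C(\C)C=O | starting material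
19 | (2E,4E,6E,8E,10E)-13-[(4R)-4-[(tert-butyldimethylsilyl)oxy]-2,6,6-trimethylcyclohex-1-en-1-yl]-2,7,11-trimethyltrideca-2,4,6,8,10-pentaen-12-ynal | O=C/C(C)=C/C=C/C=C(C)/C=C/C=C(\C)C#CC1=C(C)C[C@@H](O[Si](C)(C)C(C)(C)C)CC1(C)C | intermediate
20 | tert-butyldimethylsilyl ether of the target (all-E, 3'R) | CC1=C(C#C/C(C)=C/C=C/C(C)=C/C=C/C=C(C)/C=C/C=C(\C)C#CC2=C(C)C[C@@H](O[Si](C)(C)C(C)(C)C)CC2(C)C)C(C)(C)CC=C1 | intermediate
21 | CNP0250213.1, (all-E,3'R)-3,4-didehydro-7,8,7',8'-tetradehydro-β,β-caroten-3'-ol | CC1=C(C#C/C(C)=C/C=C/C(C)=C/C=C/C=C(C)/C=C/C=C(\C)C#CC2=C(C)C[C@@H](O)CC2(C)C)C(C)(C)CC=C1 | target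

## Count and risks

Total step count: 11. Longest linear sequence: 7 steps (12 to 21 through steps 5, 6, 7, 8, 9, 10, 11).

**Step 3 (riskiest).** The ylide may olefinate the ketone directly, or be quenched by γ-deprotonation of the enone, instead of adding to the fully substituted β-carbon; the base-mediated proton shift may also erode the C9=C10 geometry. The fallback sets out from 7 (made from 6 as in step 3) with commercial pentane-2,4-dione and acetone, and comes back at 9. Knoevenagel condensation of pentane-2,4-dione with acetone (TiCl4, pyridine, THF) should give 3-(propan-2-ylidene)pentane-2,4-dione F1, a symmetrical, doubly activated acceptor of the alkylidene β-dicarbonyl type for which this annulation is established. With 7 it should give 1-(2,6,6-trimethylcyclohexa-2,4-dien-1-yl)ethan-1-one F2, which DBU in the same flask conjugates to 1-(2,6,6-trimethylcyclohexa-1,3-dien-1-yl)ethan-1-one F3. Kinetic enolisation of the methyl ketone (LDA, THF, −78 °C) and trapping with ClP(O)(OEt)2 gives diethyl 1-(2,6,6-trimethylcyclohexa-1,3-dien-1-yl)ethenyl phosphate F4, which further LDA eliminates to 1-ethynyl-2,6,6-trimethylcyclohexa-1,3-diene F5. Sonogashira coupling of F5 with commercial (E)-3-iodobut-2-en-1-ol (PdCl2(PPh3)2, CuI, Et3N) rejoins the route at 9, with the ring made by the same two bond formations and 9E taken from the iodide.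

**Step 10.** Rotation about C9=C10 in the allylic ylide and incomplete E selectivity at C11=C12 may give geometric isomers that are hard to separate. The fallback reverses the polarity of the olefination; it sets out from 9 and 19 and comes back at 20. Oxidation of 9 (MnO2, CH2Cl2) should give (2E)-3-methyl-5-(2,6,6-trimethylcyclohexa-1,3-dien-1-yl)pent-2-en-4-ynal F6, in which C9=C10 is part of a configurationally fixed enal. Reduction of 19 (NaBH4, MeOH/THF, 0 °C) gives the C25 allylic alcohol F7, and PPh3·HBr in CH2Cl2 converts it into the C25 triphenylphosphonium bromide F8. Wittig olefination of F6 with F8 (NaOMe, CH2Cl2) gives 20; the ylide is now a polyenyl ylide remote from the acetylenic C9=C10 unit.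

**Step 2.** Oxidative addition at the tetrasubstituted bromoalkene may be slow, so that alkyne homocoupling and amine attack on the bromo enone take over. The fallback forms the C–C(sp) bond on a base-insensitive vinyl dibromide and introduces the acetyl group last; it sets out from 4 and comes back at 5. Mono-Sonogashira coupling of 4 with commercial 1,1-dibromo-2-methylprop-1-ene (Pd(PPh3)4, CuI, i-Pr2NH) should give (2E)-6-bromo-3,7-dimethylocta-2,6-dien-4-yn-1-ol F9. O-deprotonation (n-BuLi), bromine–lithium exchange (t-BuLi, THF, −78 °C) and acylation of the vinyllithium with N-methoxy-N-methylacetamide then give 5.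

## Further compounds

F1 | step 3 | 3-(propan-2-ylidene)pentane-2,4-dione | CC(=O)C(C(C)=O)=C(C)C
F2 | step 3 | 1-(2,6,6-trimethylcyclohexa-2,4-dien-1-yl)ethan-1-one | CC(=O)C1C(C)=CC=CC1(C)C
F3 | step 3 | 1-(2,6,6-trimethylcyclohexa-1,3-dien-1-yl)ethan-1-one | CC(=O)C1=C(C)C=CCC1(C)C
F4 | step 3 | diethyl 1-(2,6,6-trimethylcyclohexa-1,3-dien-1-yl)ethenyl phosphate | C=C(OP(=O)(OCC)OCC)C1=C(C)C=CCC1(C)C
F5 | step 3 | 1-ethynyl-2,6,6-trimethylcyclohexa-1,3-diene | C#CC1=C(C)C=CCC1(C)C
F6 | step 10 | (2E)-3-methyl-5-(2,6,6-trimethylcyclohexa-1,3-dien-1-yl)pent-2-en-4-ynal | CC1=C(C#C/C(C)=C/C=O)C(C)(C)CC=C1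
F7 | step 10 | (2E,4E,6E,8E,10E)-13-[(4R)-4-[(tert-butyldimethylsilyl)oxy]-2,6,6-trimethylcyclohex-1-en-1-yl]-2,7,11-trimethyltrideca-2,4,6,8,10-pentaen-12-yn-1-ol | OC/C(C)=C/C=C/C=C(C)/C=C/C=C(\C)C#CC1=C(C)C[C@@H](O[Si](C)(C)C(C)(C)C)CC1(C)C
F8 | step 10 | [(2E,4E,6E,8E,10E)-13-[(4R)-4-[(tert-butyldimethylsilyl)oxy]-2,6,6-trimethylcyclohex-1-en-1-yl]-2,7,11-trimethyltrideca-2,4,6,8,10-pentaen-12-yn-1-yl]triphenylphosphonium bromide | [Br-].c1ccccc1[P+](c1ccccc1)(c1ccccc1)C/C(C)=C/C=C/C=C(C)/C=C/C=C(\C)C#CC1=C(C)C[C@@H](O[Si](C)(C)C(C)(C)C)CC1(C)C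
F9 | step 2 | (2E)-6-bromo-3,7-dimethylocta-2,6-dien-4-yn-1-ol | OC/C=C(\C)C#CC(Br)=C(C)C
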